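**Retrosynthetic overview**
- The strategy rests on the C3–C3' bond: it links two carbons that each bear a C4 ketone and a C2 aryl carbinol. This 2,3-bis(aryl-hydroxymethyl)succinyl unit is the carbon framework of a twofold-symmetric 2,6-diaryl furofuranone dilactone, and C3/C3' are α-keto centres of the two pyranone rings C that can be equilibrated to 2,3-trans.
- Final disconnections, made in one operation: O1–C8a and O1'–C8a' (alkoxide SNAr on 2-fluoroaryl ketones) and C4–C4a and C4'–C4a' (aryl-metal addition to both lactone carbonyls). They lead back to the exo,exo dilactone and two equivalents of a 4-benzyloxy-2-fluorophenyl metal; the four benzyl ethers fall at the very end.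
- Dilactone from (2S,3S)-2,3-bis(4-benzyloxybenzyl)succinic acid by twofold benzylic oxidation with cross-capture by the carboxyl groups; diacid from oxidative enolate homocoupling of the (R)-oxazolidinone imide of 3-(4-benzyloxyphenyl)propanoic acid.
- Ring order: rings B and A are purchased; the C3–C3' bond is made first, the two γ-lactone rings second, and both pyranone rings C last, as the lactones are opened.
- Stereochemical relay: auxiliary → (S,S) succinate centres → exo (R) carbinol centres (future C2/C2') → thermodynamic trans at C3/C3'.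

Key step: step 6

Assumption: the SMILES is read as the (2R,3S,2'R,3'S) isomer (both pyranone rings 2,3-trans, the halves related by a twofold axis); the acid, the oxazolidinone and the bromofluorophenol used as starting materials are taken as purchasable.

**Step 1**
Reactants: 1 3-(4-benzyloxyphenyl)propanoic acid; 2 (R)-4-benzyloxazolidin-2-one
Product: 4 (R)-4-benzyl-3-[3-(4-benzyloxyphenyl)propanoyl]oxazolidin-2-one, via mixed pivalic anhydride 3 (not isolated)
Conditions: PivCl, Et3N, THF, −20 °C; then LiCl, 2, −20 °C → rt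
Reagents that add atoms: none
Why: N-acylation of the oxazolidinone through the mixed pivalic anhydride, whose unhindered carbonyl is attacked by the LiCl-activated nitrogen; no stereocentre is touched.

**Step 2**
Reactants: 4 (R)-4-benzyl-3-[3-(4-benzyloxyphenyl)propanoyl]oxazolidin-2-one (two molecules)
Product: 6 (4R,4'R)-3,3'-[(2S,3S)-2,3-bis(4-benzyloxybenzyl)butanedioyl]bis(4-benzyloxazolidin-2-one), via lithium Z-enolate 5 (not isolated)
Conditions: LiN(i-Pr)2, THF, −78 °C; then TiCl4 (1.1 equiv, CH2Cl2 solution), −78 → −20 °C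
Reagents that add atoms: none
Why: Oxidative enolate homocoupling, in which TiCl4 (tetravalent titanium) takes one electron from the chelated Z-enolate and the α-carbons join on the face opposite the 4-benzyl group of each (R)-auxiliary, so both new centres (the future C3–C3' bond) should be S.

**Step 3**
Reactants: 6 (S,S)-bis-imide
Product: 7 (2S,3S)-2,3-bis(4-benzyloxybenzyl)succinic acid
Conditions: LiOH, 30% H2O2, THF/H2O, 0 °C → rt; then aq Na2SO3; HCl to pH 2
Reagents that add atoms: hydrogen peroxide, OO (as lithium hydroperoxide; its inner oxygen becomes the acid OH)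
Why: Hydroperoxide cleavage of the N-acyl oxazolidinone at the exocyclic carbonyl, which is too weakly basic to epimerise the α-centres; sulfite reduces the peracid and the auxiliary 2 is recovered.

**Step 4**
Reactants: 7 (2S,3S)-2,3-bis(4-benzyloxybenzyl)succinic acid
Product: 8 (1R,2R,5R,6R)-2,6-bis(4-benzyloxyphenyl)-3,7-dioxabicyclo[3.3.0]octane-4,8-dione (exo,exo dilactone)
Conditions: DDQ (2.5 equiv), 4 Å molecular sieves, ClCH2CH2Cl, 70 °C
Reagents that add atoms: none
Why: DDQ oxidative benzylic lactonisation, in which hydride abstraction from each para-alkoxybenzyl CH2 gives a cation that is captured in a five-membered closure by the carboxyl group on the other succinate carbon; the (S,S) backbone enforces the cis ring fusion and each aryl group takes the convex exo face trans to the neighbouring carbonyl, so both new carbinol centres should be R, while Friedel–Crafts closure to an aryltetralin is disfavoured because the ring carbons ortho to the CH2 are meta to the ether oxygen.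

**Step 5**
Reactants: 9 4-bromo-3-fluorophenol
Product: 10 4-benzyloxy-1-bromo-2-fluorobenzene
Conditions: BnBr, K2CO3, acetone, reflux
Reagents that add atoms: benzyl bromide, BrCc1ccccc1
Why: Williamson ether synthesis on the phenoxide; the aryl bromide and fluoride are inert to carbonate.

**Step 6**
Reactants: 8 exo,exo dilactone; 10 4-benzyloxy-1-bromo-2-fluorobenzene (2.4 equiv)
Product: 15 (2R,3S,2'R,3'S)-7,7'-bis(benzyloxy)-2,2'-bis(4-benzyloxyphenyl)-[3,3'-bichromane]-4,4'-dione, via aryllithium 11 (not isolated), via arylcerium dichloride 12 (not isolated), via diketo-diol 13 (not isolated), via cis-cis biflavanone 14 (not isolated)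
Conditions: 10, n-BuLi, THF, −78 °C; anhydrous CeCl3, −78 °C; then 8, −78 °C; aq NH4Cl, extraction; crude 13 (not purified), Cs2CO3, DMF, 25 → 50 °C
Reagents that add atoms: none
Why: Proposed new method: bromine–lithium exchange on 10 gives 11, which is transmetalated to the weakly basic trivalent-cerium reagent 12 and adds once to each lactone carbonyl of 8 (bonds C4–C4a and C4'–C4a'), the tetrahedral lactolates surviving at −78 °C and giving on work-up the bis-lactol in equilibrium with diketo-diol 13; carbonate then opens each lactolate to a ketone plus a benzylic alkoxide, which adds to the fluorine-bearing carbon ortho to the ketone on its own backbone carbon and expels fluoride through a Meisenheimer adduct (bonds O1–C8a and O1'–C8a'). The closest known reaction types are single addition of aryllithium or arylcerium reagents to γ-lactones to give lactols, alkoxide SNAr closure of β-hydroxy 2-fluorophenyl ketones to chroman-4-ones and base-mediated cis-to-trans epimerisation of 3-substituted flavanones; their twofold, telescoped use to turn both rings of a furofuranone dilactone into two pyranones has no direct precedent. Each ring C closes by a six-membered intramolecular addition–elimination at an aromatic carbon, favoured over the seven-membered alternative in which the alkoxide would reach the aryl ring of the other half. C2 and C2' are the R carbinol carbons of 8 and keep their configuration because their C–O bonds are never broken, whereas C3 and C3' first emerge 2,3-cis (14) and are equilibrated by the same base through the C4 enolates to the diequatorial 2,3-trans S configuration; with both C2 centres R, the trans,trans product can only be the twofold-symmetric isomer 15, not the meso one. The step needs mono-addition without enolisation of the base-sensitive dilactone (secured by the cerium reagent and the stable lactolate), fluoride displacement faster than retro-aldol cleavage (the ketone activates the ortho fluorine, the benzyloxy group lies meta to the carbon attacked, and the lactol form keeps the free β-alkoxide concentration low) and C3 epimerisation without retro-oxa-Michael opening at C2 (mild carbonate, moderate temperature).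

**Step 7**
Reactants: 15 tetra-O-benzyl (2R,3S,2'R,3'S)-3,3'-biflavanone
Product: 16 (2R,3S,2'R,3'S)-7,7'-dihydroxy-2,2'-bis(4-hydroxyphenyl)-[3,3'-bichromane]-4,4'-dione (target CNP0231820.2)
Conditions: H2 (1 atm), Pd/C, EtOAc/THF, rt
Reagents that add atoms: none
Why: Catalytic hydrogenolysis of the four aryl benzyl ethers in neutral solvent, where the chromanone C2–O bonds and ketones should survive a short, monitored reaction and no base is present to epimerise C2 or C3.

**Compound list**
1 | 3-(4-benzyloxyphenyl)propanoic acid | OC(=O)CCc1ccc(OCc2ccccc2)cc1 | starting material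
2 | (R)-4-benzyloxazolidin-2-one | O=C1N[C@H](Cc2ccccc2)CO1 | starting material
3 | 3-(4-benzyloxyphenyl)propanoic pivalic anhydride | CC(C)(C)C(=O)OC(=O)CCc1ccc(OCc2ccccc2)cc1 | intermediate
4 | (R)-4-benzyl-3-[3-(4-benzyloxyphenyl)propanoyl]oxazolidin-2-one | O=C(CCc1ccc(OCc2ccccc2)cc1)N1[C@H](Cc2ccccc2)COC1=O | intermediate
5 | lithium Z-enolate of 4 | [Li]O/C(=C\Cc1ccc(OCc2ccccc2)cc1)N1[C@H](Cc2ccccc2)COC1=O | intermediate
6 | (4R,4'R)-3,3'-[(2S,3S)-2,3-bis(4-benzyloxybenzyl)butanedioyl]bis(4-benzyloxazolidin-2-one) | O=C(N1[C@H](Cc2ccccc2)COC1=O)[C@@H](Cc1ccc(OCc2ccccc2)cc1)[C@H](Cc1ccc(OCc2ccccc2)cc1)C(=O)N1[C@H](Cc2ccccc2)COC1=O | intermediate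
7 | (2S,3S)-2,3-bis(4-benzyloxybenzyl)succinic acid | OC(=O)[C@@H](Cc1ccc(OCc2ccccc2)cc1)[C@H](Cc1ccc(OCc2ccccc2)cc1)C(=O)O | intermediate
8 | (1R,2R,5R,6R)-2,6-bis(4-benzyloxyphenyl)-3,7-dioxabicyclo[3.3.0]octane-4,8-dione | O=C1O[C@@H](c3ccc(OCc4ccccc4)cc3)[C@@H]2C(=O)O[C@@H](c3ccc(OCc4ccccc4)cc3)[C@H]12 | intermediate
9 | 4-bromo-3-fluorophenol | Oc1ccc(Br)c(F)c1 | starting material
10 | 4-benzyloxy-1-bromo-2-fluorobenzene | Fc1cc(OCc2ccccc2)ccc1Br | intermediate
11 | (4-benzyloxy-2-fluorophenyl)lithium | [Li]c1ccc(OCc2ccccc2)cc1F | intermediate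
12 | (4-benzyloxy-2-fluorophenyl)cerium dichloride | Cl[Ce](Cl)c1ccc(OCc2ccccc2)cc1F | intermediate
13 | (2R,3R)-1,4-bis(4-benzyloxy-2-fluorophenyl)-2,3-bis[(R)-(4-benzyloxyphenyl)(hydroxy)methyl]butane-1,4-dione (open form of the bis-lactol) | O=C(c1ccc(OCc2ccccc2)cc1F)[C@@H]([C@@H](O)c1ccc(OCc2ccccc2)cc1)[C@H]([C@@H](O)c1ccc(OCc2ccccc2)cc1)C(=O)c1ccc(OCc2ccccc2)cc1F | intermediate
14 | (2R,3R,2'R,3'R)-7,7'-bis(benzyloxy)-2,2'-bis(4-benzyloxyphenyl)-[3,3'-bichromane]-4,4'-dione (2,3-cis in both rings) | O=C1c2ccc(OCc3ccccc3)cc2O[C@@H](c2ccc(OCc3ccccc3)cc2)[C@H]1[C@H]1C(=O)c2ccc(OCc3ccccc3)cc2O[C@H]1c1ccc(OCc2ccccc2)cc1 | intermediate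
15 | (2R,3S,2'R,3'S)-7,7'-bis(benzyloxy)-2,2'-bis(4-benzyloxyphenyl)-[3,3'-bichromane]-4,4'-dione | O=C1c2ccc(OCc3ccccc3)cc2O[C@@H](c2ccc(OCc3ccccc3)cc2)[C@@H]1[C@@H]1C(=O)c2ccc(OCc3ccccc3)cc2O[C@H]1c1ccc(OCc2ccccc2)cc1 | intermediate
16 | (2R,3S,2'R,3'S)-7,7'-dihydroxy-2,2'-bis(4-hydroxyphenyl)-[3,3'-bichromane]-4,4'-dione | O=C1c2ccc(O)cc2O[C@@H](c2ccc(O)cc2)[C@@H]1[C@@H]1C(=O)c2ccc(O)cc2O[C@H]1c1ccc(O)cc1 | target

**Step count**
Total: 7 steps. Longest linear sequence: 6 steps (steps 1, 2, 3, 4, 6, 7); step 5 supplies the second fragment.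

**Steps most likely to fail**

Step 6 (proposed new method). What may go wrong: over-addition, or enolisation with β-elimination of the dilactone, during the organometallic addition; retro-aldol fragmentation of the β-alkoxides before fluoride is displaced; incomplete cis-to-trans equilibration; or scrambling of C2 through retro-oxa-Michael opening while C3 is epimerised. The fallback uses known reactions, sets out from dilactone 8 and returns at 15. Both lactones would be opened with MeNH(OMe)·HCl and AlMe3 (CH2Cl2, 0 °C → rt) to the bis-Weinreb amide diol F1. Immediate silylation (Et3SiOTf, 2,6-lutidine, CH2Cl2, −78 °C) would give the bis-triethylsilyl ether F2. Aryllithium 11 (2.5 equiv, THF, −78 °C) would add once to each chelating amide to give the bis(2-fluoroaryl) diketone bis-silyl ether F3, whose protected carbinols cannot undergo retro-aldol cleavage. Bu4NF in THF at 0 °C would then release the alkoxides directly into the SNAr closure to 14, and a separate, monitored epimerisation (DBU, toluene, rt) would give 15.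

Step 4. What may go wrong: slow hydride abstraction from a benzylic CH2 activated by a single alkoxy group, competing oxidation at the O-benzyl CH2 groups, over-oxidation to aryl ketones, or poor exo/endo control. The fallback sets out from diacid 7 and returns at 8. Hydrogenolysis (H2, Pd/C, EtOAc/MeOH) would give (2S,3S)-2,3-bis(4-hydroxybenzyl)succinic acid F4. Free para-alkylphenols are oxidised by DDQ at room temperature (dioxane) to para-quinone methides, and capture of these far more accessible electrophiles by the carboxyl groups would give the bisphenol dilactone F5. Neutral Mitsunobu O-benzylation (BnOH, PPh3, DIAD, THF) would then restore 8.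

Step 2. What may go wrong: incomplete facial control in the radical coupling (meso or mismatched diastereomers), loss of benzyl ethers to the Lewis acid TiCl4, or low conversion to dimer. The fallback sets out from imide 4 and returns at diacid 7, forming the C3–C3' bond by an ionic SN2 reaction instead. O-Benzyl-L-tyrosine F6 (purchased) would be diazotised (NaNO2, aq H2SO4, retention through the α-lactone) to (S)-3-(4-benzyloxyphenyl)-2-hydroxypropanoic acid F7. Esterification (MeOH, cat. H2SO4) would give the methyl ester F8, and Tf2O with 2,6-lutidine (CH2Cl2, −78 °C) the (S)-triflate F9. The sodium enolate of 4 (NaN(SiMe3)2, THF, −78 °C) would displace the triflate with inversion while the auxiliary fixes the imide α-centre, giving the (2S,3S)-succinate imide methyl ester F10. LiOH/H2O2 followed by excess LiOH would remove the auxiliary and the methyl ester to give 7.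

**Further compounds**
F1 | step 6 | (2R,3R)-2,3-bis[(R)-(4-benzyloxyphenyl)(hydroxy)methyl]-N,N'-dimethoxy-N,N'-dimethylbutanediamide | CON(C)C(=O)[C@@H]([C@@H](O)c1ccc(OCc2ccccc2)cc1)[C@H]([C@@H](O)c1ccc(OCc2ccccc2)cc1)C(=O)N(C)OC
F2 | step 6 | (2R,3R)-2,3-bis[(R)-(4-benzyloxyphenyl)(triethylsilyloxy)methyl]-N,N'-dimethoxy-N,N'-dimethylbutanediamide | CON(C)C(=O)[C@@H]([C@@H](O[Si](CC)(CC)CC)c1ccc(OCc2ccccc2)cc1)[C@H]([C@@H](O[Si](CC)(CC)CC)c1ccc(OCc2ccccc2)cc1)C(=O)N(C)OC
F3 | step 6 | (2R,3R)-1,4-bis(4-benzyloxy-2-fluorophenyl)-2,3-bis[(R)-(4-benzyloxyphenyl)(triethylsilyloxy)methyl]butane-1,4-dione | O=C(c1ccc(OCc2ccccc2)cc1F)[C@@H]([C@@H](O[Si](CC)(CC)CC)c1ccc(OCc2ccccc2)cc1)[C@H]([C@@H](O[Si](CC)(CC)CC)c1ccc(OCc2ccccc2)cc1)C(=O)c1ccc(OCc2ccccc2)cc1F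
F4 | step 4 | (2S,3S)-2,3-bis(4-hydroxybenzyl)succinic acid | OC(=O)[C@@H](Cc1ccc(O)cc1)[C@H](Cc1ccc(O)cc1)C(=O)O
F5 | step 4 | (1R,2R,5R,6R)-2,6-bis(4-hydroxyphenyl)-3,7-dioxabicyclo[3.3.0]octane-4,8-dione | O=C1O[C@@H](c3ccc(O)cc3)[C@@H]2C(=O)O[C@@H](c3ccc(O)cc3)[C@H]12
F6 | step 2 | O-benzyl-L-tyrosine (purchased) | N[C@@H](Cc1ccc(OCc2ccccc2)cc1)C(=O)O
F7 | step 2 | (S)-3-(4-benzyloxyphenyl)-2-hydroxypropanoic acid | O[C@@H](Cc1ccc(OCc2ccccc2)cc1)C(=O)O
F8 | step 2 | methyl (S)-3-(4-benzyloxyphenyl)-2-hydroxypropanoate | O[C@@H](Cc1ccc(OCc2ccccc2)cc1)C(=O)OC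
F9 | step 2 | methyl (S)-3-(4-benzyloxyphenyl)-2-(trifluoromethylsulfonyloxy)propanoate | O=S(=O)(O[C@@H](Cc1ccc(OCc2ccccc2)cc1)C(=O)OC)C(F)(F)F
F10 | step 2 | methyl (2S,3S)-2,3-bis(4-benzyloxybenzyl)-4-[(R)-4-benzyl-2-oxooxazolidin-3-yl]-4-oxobutanoate | O=C(N1[C@H](Cc2ccccc2)COC1=O)[C@@H](Cc1ccc(OCc2ccccc2)cc1)[C@H](Cc1ccc(OCc2ccccc2)cc1)C(=O)OC
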